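Late in Wednesday's run the substrate goes more slowly than it did at the start, and that slowing is what we hand over. The flask on the bench was charged as listed below, and the readings of the earlier runs stand with it.

| flask | substrate | free catalyst | remark | time |
|---|---|---|---|---|
| Wednesday's | 0.24 M | 0.29 mol% | run made earlier |  |
| Tuesday's | 0.37 M | 0.29 mol% | run made earlier |  |
| Sunday's | 0.17 M | 0.14 mol% | run made earlier |  |
| flask | 0.17 M | 0.29 mol% |  | 2.0 min |

| run | time / s | substrate / % | product / % |
|---|---|---|---|
| Wednesday's | 15.0 | 91.5 | 8.8 |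
| Wednesday's | 30.0 | 86.0 | 12.9 |
| Wednesday's | 50.0 | 79.8 | 20.0 |
| Wednesday's | 60.0 | 76.9 | 22.6 |
| Wednesday's | 80.0 | 72.1 | 27.8 |
| Wednesday's | 90.0 | 69.9 | 30.0 |
| Wednesday's | 120 | 61.5 | 38.6 |
| Tuesday's | 10.0 | 94.4 | 5.1 |
| Tuesday's | 20.0 | 90.7 | 8.7 |
| Tuesday's | 30.0 | 88.5 | 13.0 |
| Tuesday's | 50.0 | 83.0 | 16.6 |
| Tuesday's | 80.0 | 75.0 | 23.7 |
| Tuesday's | 90.0 | 73.7 | 25.4 |
| Tuesday's | 120 | 67.0 | 33.3 |
| Sunday's | 10.0 | 97.7 | 2.5 |
| Sunday's | 30.0 | 92.7 | 8.3 |
| Sunday's | 60.0 | 85.9 | 14.5 |
| Sunday's | 80.0 | 81.7 | 18.5 |
| Sunday's | 120 | 74.3 | 25.3 |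

(each reading ± 0.5 percentage points)

- amount of substrate in percent of the substrate charged, at 12 s, 40 s and 2.0 min

- a reading or a percentage of product counts all its forms, free or not

Divide the mean loss rate after a run's first reading by the loss rate up to that reading, so that time drops out. Wednesday's run gives 0.504; this ratio S, the slowing ratio, is what we carry. Sunday's run, at a catalyst concentration of 2.38 × 10⁻⁴ M against Wednesday's 6.96 × 10⁻⁴ M, reads higher at 0.925, but that rests on a first loss of 2.3 percentage points against a scatter of 0.5 points.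

Our flask holds 4.93 × 10⁻⁴ M of catalyst, between those two, so please leave the charge alone: S is read against that concentration. With Wednesday's first rate, 0.00567 s⁻¹ of the charge at the same loading, we expect 93.2 % substrate at 12 s. Wednesday's S then gives 62.3 % at 2.0 min; the flask's catalyst concentration lies below Wednesday's, and Sunday's still lower one read the higher S, so we expect to find less substrate than that.

The forecast reads 93.7 %, 82 % and 60 %, at the end under our figure. Its ground: “This looks like catalyst loss that is higher order in catalyst, or dimerisation.”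

The flask gave 93.1 %, 81.8 % and 58.1 % at 12 s, 40 s and 2.0 min, so S reads 0.564, above Wednesday's.

    substrate + free catalyst → catalyst intermediate A (k = 83.0 L mol⁻¹ s⁻¹)
    catalyst intermediate A → catalyst intermediate B (k = 12.0 s⁻¹)
    catalyst intermediate B ⇌ free catalyst + product (K = 0.290 M, k = 3.40 s⁻¹)
    crystals ⇌ product, rate k4*(cs4 - [product]) while solid is left; crystals form when [product] > cs4 (solubility = 0.120 M, k = 1.30 s⁻¹)
    2 catalyst intermediate B ⇌ resting dimer (K = 5700 L mol⁻¹, k = 65.0 L mol⁻¹ s⁻¹)

Tuesday's run, at 0.00107 M, reads lower at 0.445. For the forecast to be wrong at the end, a run of this charge would have to show a different S: Sunday's S in our reckoning gives 36.6 %, below the forecast's figure. In the flask, product reached 41.7 % by 2.00 min. Meanwhile catalyst intermediate B fell from 50.1 % of the catalyst charged at 0.200 min to 30.1 % at 2.00 min, while the resting dimer, the off-cycle resting state, rose from 23.0 % to 50.9 %.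

The numbers in the tables stem from a simulated flask with made-up constants; scatter was added.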